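**Strategy.** Everything rests on opening ring C of the lower (epigallocatechin) unit at C4–C4a and O1–C8a. Ring A then enters as 3,5-bis(benzyloxy)benzyne and the O1–C2–C3–C4 chain as an open-chain bromo alcohol whose two stereocentres come from one auxiliary-controlled syn glycolate aldol. In the key step the lithium alkoxide adds to the aryne and the aryllithium so formed closes onto the CH2Br carbon, which makes both bonds in one flask. The step exploits the C5 oxygen of ring A: it polarises the C4a≡C8a aryne so that O1 goes to C8a and the carbanion appears at C4a. A bromine at C8 then steers the robinetinidol C4 cation to C6.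

Key step: step 5

Assumption: natural (+)-dihydrorobinetin (2R,3R), 3,4,5-tris(benzyloxy)benzaldehyde and 1,3-bis(benzyloxy)-5-bromobenzene are taken as catalogue compounds; flavan numbering (O1, C2, C3, C4, C4a, C5–C8, C8a) is used for both units.

**Step 1**
Reactants: 1 (S)-4-benzyloxazolidin-2-one; 2 (benzyloxy)acetyl chloride
Product: 3 (S)-4-benzyl-3-[(benzyloxy)acetyl]oxazolidin-2-one
Conditions: Et3N, DMAP (cat.), CH2Cl2, 0 °C → rt
Reagents that add atoms: none
Why: DMAP-catalysed N-acylation of the oxazolidinone by the acid chloride should give the glycolate imide without touching the auxiliary stereocentre.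

**Step 2**
Reactants: 3 (S)-4-benzyl-3-[(benzyloxy)acetyl]oxazolidin-2-one; 4 3,4,5-tris(benzyloxy)benzaldehyde
Product: 6 (S)-4-benzyl-3-[(2S,3R)-2-(benzyloxy)-3-hydroxy-3-[3,4,5-tris(benzyloxy)phenyl]propanoyl]oxazolidin-2-one, via boron enolate 5 (not isolated)
Conditions: Bu2BOTf, Et3N, CH2Cl2, −78 → 0 °C; then 4, −78 → 0 °C; H2O2, pH 7 buffer, MeOH
Reagents that add atoms: none
Why: Evans syn aldol, in which the Z boron enolate 5 reacts through a Zimmerman–Traxler chair on the face away from the benzyl group of the auxiliary, which should set the 2S and 3R centres of 6 in the syn relationship that becomes the 2,3-cis pattern of the lower unit.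

**Step 3**
Reactants: 6 the aldol adduct
Product: 7 (1R,2R)-2-(benzyloxy)-1-[3,4,5-tris(benzyloxy)phenyl]propane-1,3-diol
Conditions: LiBH4, THF, MeOH (1 equiv), 0 °C
Reagents that add atoms: none
Why: Reductive cleavage of the N-acyl oxazolidinone by LiBH4 should give the primary alcohol and release the auxiliary without touching the two stereocentres.

**Step 4**
Reactants: 7 the 1,3-diol
Product: 8 (1R,2S)-2-(benzyloxy)-3-bromo-1-[3,4,5-tris(benzyloxy)phenyl]propan-1-ol
Conditions: CBr4, PPh3, 2,6-lutidine, CH2Cl2, −20 → 0 °C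
Reagents that add atoms: carbon tetrabromide, BrC(Br)(Br)Br
Why: Appel reaction, in which the unhindered primary hydroxyl forms the alkoxyphosphonium salt and is displaced by bromide much faster than the secondary benzylic hydroxyl, so both stereocentres stay intact.

**Step 5**
Reactants: 8 (1R,2S)-2-(benzyloxy)-3-bromo-1-[3,4,5-tris(benzyloxy)phenyl]propan-1-ol; 9 1,3-bis(benzyloxy)-5-bromobenzene
Product: 13 (2R,3R)-3,5,7-tris(benzyloxy)-2-[3,4,5-tris(benzyloxy)phenyl]chromane (hexa-O-benzyl epigallocatechin), via lithium alkoxide 10 (not isolated), via 3,5-bis(benzyloxy)benzyne 11 (not isolated), via aryllithium 12 (not isolated)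
Conditions: LiTMP (lithium 2,2,6,6-tetramethylpiperidide, 1.0 equiv), THF, −78 °C; then 9 (1.5 equiv), LiTMP (1.6 equiv, slow addition), −78 → −30 °C; then rt
Reagents that add atoms: none
Why: Proposed new method: LiTMP should remove the proton of 9 between Br and OBn, and loss of LiBr gives aryne 11; alkoxide 10 adds to the aryne carbon remote from the flanking benzyloxy group (the usual 3-alkoxyaryne polarisation), which puts O1 on C8a and leaves the carbanion on C4a, between two ether oxygens, in aryllithium 12. This aryllithium then displaces bromide at the primary carbon and closes ring C by a 6-exo-tet cyclisation, so that O1–C8a and C4–C4a are made in one operation. The closest known reaction types are the addition of a heteroatom nucleophile to an aryne with capture of the aryl anion by a tethered electrophile (aryne annulation) and the Parham cycloalkylation of aryllithiums onto ω-bromoalkyl chains; their union in an alkoxide that carries its own alkyl bromide is not established. No stereocentre is formed: C2 and C3 are those of 8 and are retained, because only the O–H bond and the non-stereogenic CH2Br carbon react. The step needs regioselective addition to the unsymmetrical aryne (secured by the C5 benzyloxy group), O-arylation faster than oxetane closure of 10 (lithium counter-ion, low temperature) and substitution faster than bromine–lithium exchange, which would trigger β-elimination of benzyloxide (hence a bromide and not an iodide).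

**Step 6**
Reactants: 13 hexa-O-benzyl epigallocatechin
Product: 14 (2R,3R)-3,5,7-tris(benzyloxy)-8-bromo-2-[3,4,5-tris(benzyloxy)phenyl]chromane
Conditions: NBS (1.0 equiv), CH2Cl2, −78 → 0 °C, dark
Reagents that add atoms: N-bromosuccinimide, BrN1C(=O)CCC1=O
Why: Electrophilic aromatic bromination of the phloroglucinol-type ring A, which in 5,7-bis(benzyloxy)flavans goes to C8 (next to the ring oxygen) in preference to the more crowded C6; the bromine blocks C8 for step 9.

**Step 7**
Reactants: 15 (+)-dihydrorobinetin, (2R,3R)-3,7-dihydroxy-2-(3,4,5-trihydroxyphenyl)chroman-4-one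
Product: 16 (2R,3R)-7-(benzyloxy)-3-hydroxy-2-[3,4,5-tris(benzyloxy)phenyl]chroman-4-one
Conditions: BnBr (4.4 equiv), K2CO3, DMF, 0 °C → rt, argon
Reagents that add atoms: benzyl bromide, BrCc1ccccc1
Why: Williamson etherification of the four phenols with K2CO3, which is too weak to deprotonate the aliphatic 3-hydroxyl; the low temperature should limit base-induced epimerisation of the dihydroflavonol.

**Step 8**
Reactants: 16 the tetra-O-benzyl dihydroflavonol
Product: 17 (2R,3S,4R)-7-(benzyloxy)-2-[3,4,5-tris(benzyloxy)phenyl]chromane-3,4-diol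
Conditions: NaBH4, THF/EtOH, 0 °C → rt
Reagents that add atoms: none
Why: Borohydride reduction of the aryl ketone should give mainly the 2,3-trans-3,4-trans (4R) diol by axial delivery of hydride, as is usual for trans-dihydroflavonols; the C4 configuration is of no consequence because it is erased in step 9.

**Step 9**
Reactants: 14 the 8-bromo lower unit (3 equiv); 17 the flavan-3,4-diol
Product: 18 (2R,3S,4S)-7-(benzyloxy)-4-[(2R,3R)-3,5,7-tris(benzyloxy)-8-bromo-2-[3,4,5-tris(benzyloxy)phenyl]chroman-6-yl]-2-[3,4,5-tris(benzyloxy)phenyl]chroman-3-ol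
Conditions: BF3·OEt2 (cat.), 4 Å molecular sieves, CH2Cl2, −40 → 0 °C
Reagents that add atoms: none
Why: Friedel–Crafts alkylation (interflavan coupling) with loss of water, in which BF3 ionises the C4 hydroxyl of 17 to a benzylic cation stabilised by O1 and the 7-benzyloxy group, and C6 of 14, the only free position of its ring A, attacks the face anti to the 3-hydroxyl, which should set C4 as S (3,4-trans, 4α) under control of the adjacent C3 centre.

**Step 10**
Reactants: 18 the protected, brominated dimer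
Product: 19 robinetinidol-(4α→6)-epigallocatechin, (2R,3S,4S)-4-[(2R,3R)-3,5,7-trihydroxy-2-(3,4,5-trihydroxyphenyl)chroman-6-yl]-2-(3,4,5-trihydroxyphenyl)chromane-3,7-diol
Conditions: H2 (1 atm), Pd(OH)2/C, NaOAc, THF/MeOH/H2O, rt
Reagents that add atoms: none
Why: Hydrogenolysis over Pd(OH)2/C should cleave all ten benzyl ethers and the aryl C–Br bond in one operation, with NaOAc taking up the HBr so that the interflavan bond and the stereocentres are not exposed to acid.

**Compound list**

1 | (S)-4-benzyloxazolidin-2-one | O=C1OC[C@H](Cc2ccccc2)N1 | starting material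
2 | (benzyloxy)acetyl chloride | ClC(=O)COCc1ccccc1 | starting material
3 | (S)-4-benzyl-3-[(benzyloxy)acetyl]oxazolidin-2-one | O=C1OC[C@H](Cc2ccccc2)N1C(=O)COCc1ccccc1 | intermediate
4 | 3,4,5-tris(benzyloxy)benzaldehyde | O=Cc1cc(OCc2ccccc2)c(OCc2ccccc2)c(OCc2ccccc2)c1 | starting material
5 | (Z)-dibutylboron enolate of 3 | CCCCB(CCCC)O/C(N1C(=O)OC[C@@H]1Cc1ccccc1)=C\OCc1ccccc1 | intermediate (not isolated)
6 | (S)-4-benzyl-3-[(2S,3R)-2-(benzyloxy)-3-hydroxy-3-[3,4,5-tris(benzyloxy)phenyl]propanoyl]oxazolidin-2-one | O=C1OC[C@H](Cc2ccccc2)N1C(=O)[C@@H](OCc1ccccc1)[C@@H](c1cc(OCc2ccccc2)c(OCc2ccccc2)c(OCc2ccccc2)c1)O | intermediate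
7 | (1R,2R)-2-(benzyloxy)-1-[3,4,5-tris(benzyloxy)phenyl]propane-1,3-diol | OC[C@@H](OCc1ccccc1)[C@@H](c1cc(OCc2ccccc2)c(OCc2ccccc2)c(OCc2ccccc2)c1)O | intermediate
8 | (1R,2S)-2-(benzyloxy)-3-bromo-1-[3,4,5-tris(benzyloxy)phenyl]propan-1-ol | BrC[C@@H](OCc1ccccc1)[C@@H](c1cc(OCc2ccccc2)c(OCc2ccccc2)c(OCc2ccccc2)c1)O | intermediate
9 | 1,3-bis(benzyloxy)-5-bromobenzene | Brc1cc(OCc2ccccc2)cc(OCc2ccccc2)c1 | starting material
10 | lithium (1R,2S)-2-(benzyloxy)-3-bromo-1-[3,4,5-tris(benzyloxy)phenyl]propan-1-olate | BrC[C@@H](OCc1ccccc1)[C@@H](c1cc(OCc2ccccc2)c(OCc2ccccc2)c(OCc2ccccc2)c1)O[Li] | intermediate (not isolated)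
11 | 3,5-bis(benzyloxy)benzyne | C1#CC(OCc2ccccc2)=CC(OCc2ccccc2)=C1 | intermediate (not isolated)
12 | [2-[(1R,2S)-2-(benzyloxy)-3-bromo-1-[3,4,5-tris(benzyloxy)phenyl]propoxy]-4,6-bis(benzyloxy)phenyl]lithium | BrC[C@@H](OCc1ccccc1)[C@@H](c1cc(OCc2ccccc2)c(OCc2ccccc2)c(OCc2ccccc2)c1)Oc1cc(OCc2ccccc2)cc(OCc2ccccc2)c1[Li] | intermediate (not isolated)
13 | (2R,3R)-3,5,7-tris(benzyloxy)-2-[3,4,5-tris(benzyloxy)phenyl]chromane | C(c1ccccc1)Oc1cc(OCc2ccccc2)c2C[C@@H](OCc3ccccc3)[C@@H](c3cc(OCc4ccccc4)c(OCc4ccccc4)c(OCc4ccccc4)c3)Oc2c1 | intermediate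
14 | (2R,3R)-3,5,7-tris(benzyloxy)-8-bromo-2-[3,4,5-tris(benzyloxy)phenyl]chromane | C(c1ccccc1)Oc1cc(OCc2ccccc2)c2C[C@@H](OCc3ccccc3)[C@@H](c3cc(OCc4ccccc4)c(OCc4ccccc4)c(OCc4ccccc4)c3)Oc2c1Br | intermediate
15 | (+)-dihydrorobinetin, (2R,3R)-3,7-dihydroxy-2-(3,4,5-trihydroxyphenyl)chroman-4-one | Oc1ccc2c(c1)O[C@H](c1cc(O)c(O)c(O)c1)[C@@H](O)C2=O | starting material
16 | (2R,3R)-7-(benzyloxy)-3-hydroxy-2-[3,4,5-tris(benzyloxy)phenyl]chroman-4-one | C(c1ccccc1)Oc1ccc2c(c1)O[C@H](c1cc(OCc3ccccc3)c(OCc3ccccc3)c(OCc3ccccc3)c1)[C@@H](O)C2=O | intermediate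
17 | (2R,3S,4R)-7-(benzyloxy)-2-[3,4,5-tris(benzyloxy)phenyl]chromane-3,4-diol | C(c1ccccc1)Oc1ccc2c(c1)O[C@H](c1cc(OCc3ccccc3)c(OCc3ccccc3)c(OCc3ccccc3)c1)[C@@H](O)[C@@H]2O | intermediate
18 | (2R,3S,4S)-7-(benzyloxy)-4-[(2R,3R)-3,5,7-tris(benzyloxy)-8-bromo-2-[3,4,5-tris(benzyloxy)phenyl]chroman-6-yl]-2-[3,4,5-tris(benzyloxy)phenyl]chroman-3-ol | C(c1ccccc1)Oc1ccc2c(c1)O[C@H](c1cc(OCc3ccccc3)c(OCc3ccccc3)c(OCc3ccccc3)c1)[C@@H](O)[C@@H]2c1c(OCc3ccccc3)c(Br)c2c(c1OCc3ccccc3)C[C@@H](OCc1ccccc1)[C@@H](c1cc(OCc3ccccc3)c(OCc3ccccc3)c(OCc3ccccc3)c1)O2 | intermediate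
19 | robinetinidol-(4α→6)-epigallocatechin (CNP0311915.2) | Oc1ccc2c(c1)O[C@H](c1cc(O)c(O)c(O)c1)[C@@H](O)[C@@H]2c1c(O)cc2c(c1O)C[C@@H](O)[C@@H](c1cc(O)c(O)c(O)c1)O2 | target

**Step count and risks**

Total step count: 10. Longest linear sequence: 8 steps (steps 1–6, 9 and 10); the upper unit takes steps 7 and 8 before the union.

Steps most likely to fail:

1. Step 5 (proposed new method). The hindered lithium alkoxide may capture the aryne too slowly, so that the aryne is consumed by the amide base or by aryllithium species. The bromo alkoxide may also close to an oxetane before it is arylated, or the aryllithium may be protonated before ring closure. The fallback sets out from 8 and comes back at 13, making the same two bonds in the opposite order by known reactions. Bromo alcohol 8 would be closed with KOtBu in THF to (2R,3R)-3-(benzyloxy)-2-[3,4,5-tris(benzyloxy)phenyl]oxetane F1 (intramolecular Williamson etherification). Commercial 5-fluorobenzene-1,3-diol would be benzylated (BnBr, K2CO3, DMF) to 1,3-bis(benzyloxy)-5-fluorobenzene F2. n-BuLi in THF at −78 °C should lithiate F2 between fluorine and a benzyloxy group to give [2,4-bis(benzyloxy)-6-fluorophenyl]lithium F3. BF3·OEt2 and F1 at −78 °C should then open the oxetane by substitution at its unsubstituted CH2 carbon, the less hindered site, and give (1R,2R)-2-(benzyloxy)-3-[2,4-bis(benzyloxy)-6-fluorophenyl]-1-[3,4,5-tris(benzyloxy)phenyl]propan-1-ol F4. KOtBu in DMF at 80 °C would close ring C by intramolecular nucleophilic aromatic substitution of fluoride by the alkoxide and give 13.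

2. Step 9. Facial selectivity at C4 of the 5-deoxy flavanyl cation may be poor, and the electrophile may condense with itself through its own ring A in competition with attack by the hindered C6 position of 14. The fallback sets out from 17 and comes back at 18. Diol 17 would be acetylated (Ac2O, pyridine, DMAP) to (2R,3R,4R)-7-(benzyloxy)-2-[3,4,5-tris(benzyloxy)phenyl]chromane-3,4-diyl diacetate F5. With TMSOTf in CH2Cl2 at −78 °C the 4-acetate should leave with participation of the 3-acetate, so that 14 can only attack the bridged acetoxonium ion from the α-face. The product, (2R,3S,4S)-7-(benzyloxy)-4-[(2R,3R)-3,5,7-tris(benzyloxy)-8-bromo-2-[3,4,5-tris(benzyloxy)phenyl]chroman-6-yl]-2-[3,4,5-tris(benzyloxy)phenyl]chroman-3-yl acetate F6, would be deacetylated with K2CO3 in MeOH/THF to give 18.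

3. Step 4. The electron-rich benzylic hydroxyl may also be activated, leading to ionisation with loss of configuration at C1 or to double bromination. The fallback sets out from 7 and comes back at 8. Diol 7 would be sulfonylated at the primary hydroxyl only (TsCl, Et3N, Bu2SnO cat., CH2Cl2, 0 °C) to give (2R,3R)-2-(benzyloxy)-3-hydroxy-3-[3,4,5-tris(benzyloxy)phenyl]propyl 4-methylbenzenesulfonate F7. LiBr in acetone would then exchange tosylate for bromide (Finkelstein-type substitution) and give 8 without any activation of the benzylic position.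

**Further compounds**

F1 | step 5 | (2R,3R)-3-(benzyloxy)-2-[3,4,5-tris(benzyloxy)phenyl]oxetane | C1[C@@H](OCc2ccccc2)[C@@H](c2cc(OCc3ccccc3)c(OCc3ccccc3)c(OCc3ccccc3)c2)O1
F2 | step 5 | 1,3-bis(benzyloxy)-5-fluorobenzene | Fc1cc(OCc2ccccc2)cc(OCc2ccccc2)c1
F3 | step 5 | [2,4-bis(benzyloxy)-6-fluorophenyl]lithium | [Li]c1c(F)cc(OCc2ccccc2)cc1OCc1ccccc1
F4 | step 5 | (1R,2R)-2-(benzyloxy)-3-[2,4-bis(benzyloxy)-6-fluorophenyl]-1-[3,4,5-tris(benzyloxy)phenyl]propan-1-ol | Fc1cc(OCc2ccccc2)cc(OCc2ccccc2)c1C[C@@H](OCc1ccccc1)[C@@H](c1cc(OCc2ccccc2)c(OCc2ccccc2)c(OCc2ccccc2)c1)O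
F5 | step 9 | (2R,3R,4R)-7-(benzyloxy)-2-[3,4,5-tris(benzyloxy)phenyl]chromane-3,4-diyl diacetate (3,4-di-O-acetate of 17) | C(c1ccccc1)Oc1ccc2c(c1)O[C@H](c1cc(OCc3ccccc3)c(OCc3ccccc3)c(OCc3ccccc3)c1)[C@@H](OC(C)=O)[C@@H]2OC(C)=O
F6 | step 9 | (2R,3S,4S)-7-(benzyloxy)-4-[(2R,3R)-3,5,7-tris(benzyloxy)-8-bromo-2-[3,4,5-tris(benzyloxy)phenyl]chroman-6-yl]-2-[3,4,5-tris(benzyloxy)phenyl]chroman-3-yl acetate | C(c1ccccc1)Oc1ccc2c(c1)O[C@H](c1cc(OCc3ccccc3)c(OCc3ccccc3)c(OCc3ccccc3)c1)[C@@H](OC(C)=O)[C@@H]2c1c(OCc3ccccc3)c(Br)c2c(c1OCc3ccccc3)C[C@@H](OCc1ccccc1)[C@@H](c1cc(OCc3ccccc3)c(OCc3ccccc3)c(OCc3ccccc3)c1)O2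
F7 | step 4 | (2R,3R)-2-(benzyloxy)-3-hydroxy-3-[3,4,5-tris(benzyloxy)phenyl]propyl 4-methylbenzenesulfonate | Cc1ccc(cc1)S(=O)(=O)OC[C@@H](OCc1ccccc1)[C@@H](c1cc(OCc2ccccc2)c(OCc2ccccc2)c(OCc2ccccc2)c1)O
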